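## Retrosynthetic overview

1. Target 20 ⇐ tris-PMB ether 19 by one neutral hydrogenolysis.
2. 19 ⇐ open-chain aryl boronate/aryl bromide 15 + vinylmagnesium chloride 16: a macrocyclising conjunctive coupling in which ring A shifts 1,2 from boron to carbon. This forms the ring A–CH bond, sets the S centre and closes the 18-membered ring; C–B oxidation follows in the same flask.
3. 15 ⇐ styrene 7 (rings C and D) + iodide/boronate 13 (rings A and B): hydroboration and B-alkyl Suzuki coupling make the ethylene bridge.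
4. 7 and 13 both ⇐ aldehyde 4 (from 2-fluorophenol). Ring C/D branch: SNAr with 3-bromophenol, then Wittig. Ring A/B branch: SNAr with PMB alcohol, Baeyer–Villiger, Ullmann coupling with 1,4-diiodobenzene, iridium C–H borylation.
5. All four benzene rings are bought; the only ring formed is the macrocycle (step 10).

Ring letters: A = trioxygenated ring bearing the carbinol; B = para-phenylene; C = ring with the single free OH; D = meta-phenylene. PMB = 4-methoxybenzyl; pin = pinacolato; 9-BBN = 9-borabicyclo[3.3.1]nonane.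

Assumption: (Rp,Rp)-MandyPhos is taken as the ligand enantiomer that leads to the S boronic ester; should it lead to R, (Sp,Sp)-MandyPhos is used and nothing else changes.

## Route

Step 1
Reactants: 1 2-fluorophenol
Product: 2 1-fluoro-2-[(4-methoxybenzyl)oxy]benzene
Conditions: PMBCl, K2CO3, DMF, 60 °C
Reagents that add atoms: 4-methoxybenzyl chloride, COc1ccc(CCl)cc1
Why: Williamson ether synthesis; the phenoxide displaces the benzylic chloride cleanly.

Step 2
Reactants: 2 1-fluoro-2-[(4-methoxybenzyl)oxy]benzene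
Product: 4 2-fluoro-3-[(4-methoxybenzyl)oxy]benzaldehyde, via aryllithium 3 (not isolated)
Conditions: n-BuLi, PMDTA, THF, –78 °C; DMF, –78 °C to 0 °C; H2O
Reagents that add atoms: N,N-dimethylformamide, CN(C)C=O
Why: Directed ortho-metalation; with PMDTA on lithium the ether oxygen cannot guide the base, so the most acidic C–H next to fluorine is removed, and DMF formylates the aryllithium.

Step 3
Reactants: 4 2-fluoro-3-[(4-methoxybenzyl)oxy]benzaldehyde, 5 3-bromophenol
Product: 6 2-(3-bromophenoxy)-3-[(4-methoxybenzyl)oxy]benzaldehyde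
Conditions: K2CO3, DMF, 110 °C
Reagents that add atoms: none
Why: SNAr; the fluoride ortho to the formyl group is displaced by the phenoxide, and the aryl bromide is inert.

Step 4
Reactants: 6 2-(3-bromophenoxy)-3-[(4-methoxybenzyl)oxy]benzaldehyde
Product: 7 2-(3-bromophenoxy)-1-ethenyl-3-[(4-methoxybenzyl)oxy]benzene
Conditions: Ph3PCH3Br, KOtBu, THF, 0 °C to rt
Reagents that add atoms: methyltriphenylphosphonium bromide, C[P+](c1ccccc1)(c1ccccc1)c1ccccc1.[Br-]
Why: Wittig methylenation of an aryl aldehyde, which leaves ethers and the aryl bromide untouched.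

Step 5
Reactants: 4 2-fluoro-3-[(4-methoxybenzyl)oxy]benzaldehyde
Product: 8 2,3-bis[(4-methoxybenzyl)oxy]benzaldehyde
Conditions: 4-methoxybenzyl alcohol, Cs2CO3, DMSO, 70 °C
Reagents that add atoms: 4-methoxybenzyl alcohol, COc1ccc(CO)cc1
Why: SNAr with an alkoxide on the same formyl-activated fluoride, which installs the future middle oxygen of ring A already protected.

Step 6
Reactants: 8 2,3-bis[(4-methoxybenzyl)oxy]benzaldehyde
Product: 10 2,3-bis[(4-methoxybenzyl)oxy]phenol, via aryl formate 9 (not isolated)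
Conditions: mCPBA, CH2Cl2, 0 °C to rt; then K2CO3 (cat.), MeOH, rt
Reagents that add atoms: 3-chloroperoxybenzoic acid, OOC(=O)c1cccc(Cl)c1
Why: Baeyer–Villiger oxidation; the electron-rich aryl group migrates to oxygen, and methanolysis of the formate frees the phenol.

Step 7
Reactants: 10 2,3-bis[(4-methoxybenzyl)oxy]phenol, 11 1,4-diiodobenzene (3 equiv)
Product: 12 1-(4-iodophenoxy)-2,3-bis[(4-methoxybenzyl)oxy]benzene
Conditions: CuI (10 mol%), picolinic acid (20 mol%), K3PO4, DMSO, 80 °C
Reagents that add atoms: none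
Why: Ullmann-type copper-catalysed O-arylation of a phenol with one ortho substituent; excess diiodide keeps the coupling on one iodine only.

Step 8
Reactants: 12 1-(4-iodophenoxy)-2,3-bis[(4-methoxybenzyl)oxy]benzene
Product: 13 2-{3-(4-iodophenoxy)-4,5-bis[(4-methoxybenzyl)oxy]phenyl}-4,4,5,5-tetramethyl-1,3,2-dioxaborolane
Conditions: [Ir(OMe)(cod)]2 (1.5 mol%), 4,4'-di-tert-butyl-2,2'-bipyridine (3 mol%), B2pin2 (0.6 equiv), THF, 60 °C
Reagents that add atoms: bis(pinacolato)diboron, CC1(C)OB(OC1(C)C)B1OC(C)(C)C(C)(C)O1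
Why: Sterically controlled iridium-catalysed C–H borylation; the ring A position para to the middle oxygen is the only C–H in the molecule with no ortho substituent (ring B and the PMB rings are 1,4-disubstituted), and aryl iodides are tolerated.

Step 9
Reactants: 7 2-(3-bromophenoxy)-1-ethenyl-3-[(4-methoxybenzyl)oxy]benzene, 13 2-{3-(4-iodophenoxy)-4,5-bis[(4-methoxybenzyl)oxy]phenyl}-4,4,5,5-tetramethyl-1,3,2-dioxaborolane
Product: 15 open-chain pinacol boronate in which ring B of 13 carries, in place of iodine, the 2-arylethyl chain that comes from 7 (ring A Bpin and ring D bromide both kept), via B-alkyl-9-BBN adduct 14 (not isolated)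
Conditions: 9-BBN, THF, rt; then 13, PdCl2(dppf) (5 mol%), K3PO4·H2O, DMF, 25 °C
Reagents that add atoms: none
Why: Anti-Markovnikov hydroboration followed by B-alkyl Suzuki–Miyaura coupling; at room temperature the aryl iodide reacts far ahead of the aryl bromide, and the Lewis-acidic alkyl-9-BBN is activated by phosphate and transmetalates far ahead of the aryl pinacol boronate.

Step 10
Reactants: 15 open-chain pinacol boronate (ring A Bpin, ring D bromide), 16 vinylmagnesium chloride
Product: 19 tris-PMB ether of the target with the free S benzylic alcohol, via vinylborate ate complex 17 (not isolated), via macrocyclic S boronic ester 18 (not isolated)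
Conditions: 16 (1.05 equiv), THF, 0 °C; NaOTf, DMSO; syringe-pump addition over 12 h to Pd(OAc)2 (5 mol%), (Rp,Rp)-MandyPhos (6 mol%), THF, 60 °C, 2 mM final; then 3 M NaOH, 30% H2O2, 0 °C to rt
Reagents that add atoms: hydrogen peroxide, OO
Why: Proposed new method: a macrocyclising conjunctive cross-coupling; zerovalent palladium inserts into the ring D C–Br bond, NaOTf removes bromide, and the cationic divalent aryl palladium binds the vinyl group of the tethered four-coordinate borate, which triggers an anti 1,2-shift of the ring A aryl from boron to the internal carbon while the terminal carbon bonds to palladium; the chiral diphosphine selects the alkene face and so sets the S centre, reductive elimination closes the 18-membered ring, slow addition at 2 mM keeps the process intramolecular, and NaOH/H2O2 oxidises C–B to C–OH with retention; the closest known reaction is the intermolecular palladium/MandyPhos conjunctive coupling of aryl(vinyl)boron ate complexes with aryl halides or triflates, which has not been used to close a macrocycle.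

Step 11
Reactants: 19 tris-PMB ether of the target with the free S benzylic alcohol
Product: 20 CNP0333307.1
Conditions: H2 (1 atm), 10% Pd/C, EtOAc/EtOH, rt
Reagents that add atoms: none
Why: Hydrogenolysis of three phenolic PMB ethers under neutral conditions; no acid is present, so the electron-rich benzylic carbinol is not ionised and the S centre is kept.

## Compound list

1 | 2-fluorophenol | Oc1ccccc1F | starting material
2 | 1-fluoro-2-[(4-methoxybenzyl)oxy]benzene | COc1ccc(COc2ccccc2F)cc1 | intermediate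
3 | {2-fluoro-3-[(4-methoxybenzyl)oxy]phenyl}lithium (not isolated) | [Li]c1cccc(OCc2ccc(OC)cc2)c1F | intermediate
4 | 2-fluoro-3-[(4-methoxybenzyl)oxy]benzaldehyde | O=Cc1cccc(OCc2ccc(OC)cc2)c1F | intermediate
5 | 3-bromophenol | Oc1cccc(Br)c1 | starting material
6 | 2-(3-bromophenoxy)-3-[(4-methoxybenzyl)oxy]benzaldehyde | O=Cc1cccc(OCc2ccc(OC)cc2)c1Oc1cccc(Br)c1 | intermediate
7 | 2-(3-bromophenoxy)-1-ethenyl-3-[(4-methoxybenzyl)oxy]benzene | C=Cc1cccc(OCc2ccc(OC)cc2)c1Oc1cccc(Br)c1 | intermediate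
8 | 2,3-bis[(4-methoxybenzyl)oxy]benzaldehyde | O=Cc1cccc(OCc2ccc(OC)cc2)c1OCc1ccc(OC)cc1 | intermediate
9 | 2,3-bis[(4-methoxybenzyl)oxy]phenyl formate (not isolated) | O=COc1cccc(OCc2ccc(OC)cc2)c1OCc1ccc(OC)cc1 | intermediate
10 | 2,3-bis[(4-methoxybenzyl)oxy]phenol | Oc1cccc(OCc2ccc(OC)cc2)c1OCc1ccc(OC)cc1 | intermediate
11 | 1,4-diiodobenzene | Ic1ccc(I)cc1 | starting material
12 | 1-(4-iodophenoxy)-2,3-bis[(4-methoxybenzyl)oxy]benzene | Ic1ccc(Oc2cccc(OCc3ccc(OC)cc3)c2OCc2ccc(OC)cc2)cc1 | intermediate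
13 | 2-{3-(4-iodophenoxy)-4,5-bis[(4-methoxybenzyl)oxy]phenyl}-4,4,5,5-tetramethyl-1,3,2-dioxaborolane | CC1(C)OB(OC1(C)C)c1cc(Oc2ccc(I)cc2)c(OCc2ccc(OC)cc2)c(OCc2ccc(OC)cc2)c1 | intermediate
14 | 9-(2-{2-(3-bromophenoxy)-3-[(4-methoxybenzyl)oxy]phenyl}ethyl)-9-borabicyclo[3.3.1]nonane (not isolated) | Brc1cccc(Oc2c(CCB3C4CCCC3CCC4)cccc2OCc2ccc(OC)cc2)c1 | intermediate
15 | 2-{3-[4-(2-{2-(3-bromophenoxy)-3-[(4-methoxybenzyl)oxy]phenyl}ethyl)phenoxy]-4,5-bis[(4-methoxybenzyl)oxy]phenyl}-4,4,5,5-tetramethyl-1,3,2-dioxaborolane | CC1(C)OB(OC1(C)C)c1cc(Oc2ccc(CCc3cccc(OCc4ccc(OC)cc4)c3Oc3cccc(Br)c3)cc2)c(OCc2ccc(OC)cc2)c(OCc2ccc(OC)cc2)c1 | intermediate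
16 | vinylmagnesium chloride | C=C[Mg]Cl | starting material
17 | chloromagnesium salt of the ethenyl(pinacolato)borate formed from 15 and 16 (not isolated) | C=C[B-]1(OC(C)(C)C(C)(C)O1)c1cc(Oc2ccc(CCc3cccc(OCc4ccc(OC)cc4)c3Oc3cccc(Br)c3)cc2)c(OCc2ccc(OC)cc2)c(OCc2ccc(OC)cc2)c1.[Mg+]Cl | intermediate
18 | macrocyclic S pinacol boronic ester: the tris-PMB ether of the target with Bpin in place of the carbinol OH (not isolated) | COc1ccc(COc2cc3cc(c2OCc2ccc(OC)cc2)Oc2ccc(cc2)CCc2cccc(OCc4ccc(OC)cc4)c2Oc2cccc(c2)C[C@@H]3B5OC(C)(C)C(C)(C)O5)cc1 | intermediate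
19 | tris-PMB ether of the target (both ring A hydroxyls and the ring C hydroxyl as 4-methoxybenzyl ethers), S carbinol free | COc1ccc(COc2cc3cc(c2OCc2ccc(OC)cc2)Oc2ccc(cc2)CCc2cccc(OCc4ccc(OC)cc4)c2Oc2cccc(c2)C[C@@H]3O)cc1 | intermediate
20 | CNP0333307.1, S configuration at the carbinol carbon | Oc1cc2cc(c1O)Oc1ccc(cc1)CCc1cccc(O)c1Oc1cccc(c1)C[C@@H]2O | target

## Step count and risks

Total steps: 11. Longest linear sequence: 9 (steps 1, 2, 5, 6, 7, 8, 9, 10, 11).

**Step 10 (proposed new macrocyclising conjunctive coupling).** The ring closure may lose to oligomerisation or to direct Suzuki-type transfer, and the tether may lower the enantioselectivity. The fallback sets out from phenol 10 and comes back at 19, using only known reaction types. Phenol 10 is coupled with 1-chloro-4-iodobenzene (Clc1ccc(I)cc1) under the CuI/picolinic acid conditions of step 7 to give 1-(4-chlorophenoxy)-2,3-bis[(4-methoxybenzyl)oxy]benzene F1. Iridium-catalysed borylation as in step 8 gives 2-{3-(4-chlorophenoxy)-4,5-bis[(4-methoxybenzyl)oxy]phenyl}-4,4,5,5-tetramethyl-1,3,2-dioxaborolane F2. The ate complex of F2 and 16 is then joined with bromide 7 in an ordinary intermolecular conjunctive coupling (Pd(OAc)2, (Rp,Rp)-MandyPhos, NaOTf, THF/DMSO, 60 °C; then NaOH, H2O2); the aryl chloride does not react. This gives (1S)-1-{3-(4-chlorophenoxy)-4,5-bis[(4-methoxybenzyl)oxy]phenyl}-2-(3-{2-ethenyl-6-[(4-methoxybenzyl)oxy]phenoxy}phenyl)ethan-1-ol F3. Finally 9-BBN (excess, THF) adds to the vinyl group of F3, and an intramolecular B-alkyl Suzuki coupling on the aryl chloride (Pd(OAc)2, SPhos, K3PO4, THF/H2O, 65 °C, 2 mM) closes the macrocycle at the ethylene bridge and gives 19.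

**Step 9 (chemoselective B-alkyl Suzuki coupling).** The aryl pinacol boronate or the aryl bromide may take part. The fallback sets out from aldehyde 6 and comes back at 15. Aldehyde 6 is converted with dimethyl (1-diazo-2-oxopropyl)phosphonate and K2CO3 in MeOH into 2-(3-bromophenoxy)-1-ethynyl-3-[(4-methoxybenzyl)oxy]benzene F4. Sonogashira coupling of F4 with iodide 13 (PdCl2(PPh3)2, CuI, Et3N, THF, rt; no boron activation, iodide only) gives 2-{3-[4-({2-(3-bromophenoxy)-3-[(4-methoxybenzyl)oxy]phenyl}ethynyl)phenoxy]-4,5-bis[(4-methoxybenzyl)oxy]phenyl}-4,4,5,5-tetramethyl-1,3,2-dioxaborolane F5. Diimide reduction of the alkyne (excess TsNHNH2, NaOAc, DME/H2O, reflux), which spares the bromide, the boronate and the PMB ethers, gives 15.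

**Step 2 (ortho-lithiation next to fluorine).** The base may instead attack the PMB benzylic position or the position next to oxygen. The fallback sets out from 1 and comes back at 4. Phenol 1 is silylated (TIPSCl, imidazole, DMF) to (2-fluorophenoxy)tri(propan-2-yl)silane F6, which has no benzylic hydrogens and whose bulky silyl group shields the oxygen side. s-BuLi (THF, –78 °C) then lithiates next to fluorine, and DMF gives 2-fluoro-3-{[tri(propan-2-yl)silyl]oxy}benzaldehyde F7. One-pot desilylation and alkylation (CsF, PMBCl, DMF, rt) gives 4.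

## Further compounds

F1 | step 10 | 1-(4-chlorophenoxy)-2,3-bis[(4-methoxybenzyl)oxy]benzene | Clc1ccc(Oc2cccc(OCc3ccc(OC)cc3)c2OCc2ccc(OC)cc2)cc1
F2 | step 10 | 2-{3-(4-chlorophenoxy)-4,5-bis[(4-methoxybenzyl)oxy]phenyl}-4,4,5,5-tetramethyl-1,3,2-dioxaborolane | CC1(C)OB(OC1(C)C)c1cc(Oc2ccc(Cl)cc2)c(OCc2ccc(OC)cc2)c(OCc2ccc(OC)cc2)c1
F3 | step 10 | (1S)-1-{3-(4-chlorophenoxy)-4,5-bis[(4-methoxybenzyl)oxy]phenyl}-2-(3-{2-ethenyl-6-[(4-methoxybenzyl)oxy]phenoxy}phenyl)ethan-1-ol | O[C@@H](Cc1cccc(Oc2c(C=C)cccc2OCc2ccc(OC)cc2)c1)c1cc(Oc2ccc(Cl)cc2)c(OCc2ccc(OC)cc2)c(OCc2ccc(OC)cc2)c1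
F4 | step 9 | 2-(3-bromophenoxy)-1-ethynyl-3-[(4-methoxybenzyl)oxy]benzene | C#Cc1cccc(OCc2ccc(OC)cc2)c1Oc1cccc(Br)c1
F5 | step 9 | 2-{3-[4-({2-(3-bromophenoxy)-3-[(4-methoxybenzyl)oxy]phenyl}ethynyl)phenoxy]-4,5-bis[(4-methoxybenzyl)oxy]phenyl}-4,4,5,5-tetramethyl-1,3,2-dioxaborolane | CC1(C)OB(OC1(C)C)c1cc(Oc2ccc(C#Cc3cccc(OCc4ccc(OC)cc4)c3Oc3cccc(Br)c3)cc2)c(OCc2ccc(OC)cc2)c(OCc2ccc(OC)cc2)c1
F6 | step 2 | (2-fluorophenoxy)tri(propan-2-yl)silane | CC(C)[Si](Oc1ccccc1F)(C(C)C)C(C)C
F7 | step 2 | 2-fluoro-3-{[tri(propan-2-yl)silyl]oxy}benzaldehyde | O=Cc1cccc(O[Si](C(C)C)(C(C)C)C(C)C)c1F
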